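**Plan**

1. Retrosynthetic cuts, in order: (a) the ten silyl ethers; (b) the chalcone C=C (Wittig, ylide 14); (c) the bond from C5 of the central resorcinol ring to C2 of the tetrahydrofuran, giving phenol 32 and methyl acetal 12; (d) in 32 the dihydrobenzofuran O–C2 bond, the C2–aryl bond, the lactone C3–aryl bond and the C4–aryl bond of a chromanone; (e) in 12 the ring O–C2 acetal bond, the C4–C5 aldol bond and the C3–C4 bond.
2. Forward order: coumarin → 4-arylchromanone → trans-3,4-diaryl lactone → lactol → carbinol → acid closes the dihydrobenzofuran (32); separately photoredox alkylation → anti aldol → acetal closure forms the tetrahydrofuran (12); 32 and 12 are joined, the chalcone is added and all silicon is removed last.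
3. Stereochemistry: the diarylmethine carbon comes from the rhodium/(R)-SEGPHOS addition; benzofuran C3 from trans equilibration in the lactone ring; benzofuran C2 settles trans to C3 in the cationic closure; tetrahydrofuran C3 comes from the imidazolidinone catalyst, C5 from the aldol relative to C3, C4 from epimerisation, and C2 from the key step.
4. Enabling feature: tetrahydrofuran C2 is bonded to ring oxygen O1, so a 2-methoxy precursor ionises to an oxocarbenium ion. C5 of the central ring is ortho to the free C4 hydroxyl and para to the C2 oxygen, so the ion is taken up at that oxygen and passed on to C5. The new C2–O1 bond is the benzylic ether of a 2,4-dioxygenated ring and ionises reversibly, so both anomers of 12 and any C2 epimer of the product drain into the all-trans ring.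

Key step: step 20

Remark on notation: TBSO = tert-butyldimethylsilyloxy, TIPSO = triisopropylsilyloxy, MOMO = methoxymethoxy. Tetrahydrofuran locants follow the target (O1, C2 coupling carbon, C3 benzyl, C4 aroyl, C5 aryl). Central-ring locants: C1 bears the methine carbon, C2 and C4 bear oxygen, C5 is the coupling site.

Remark on the chemistry (assumption): acetal, lactol and carbinol centres that are erased later (in 11, 12, 27, 30, 31, 34) are carried as epimer mixtures. The facial sense of the two chiral catalysts is assigned from the accepted models, and the enantiomeric catalyst would be used if the sense proved opposite.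

**Route**

Step 1
Reactants: 1 1-(2,4-dihydroxyphenyl)ethan-1-one
Product: 2 triisopropyl{1-[2,4-bis(TIPSO)phenyl]ethenyloxy}silane
Conditions: i-Pr3SiOTf (3.3 equiv), Et3N, CH2Cl2, 0 °C to rt
Reagents that add atoms: triisopropylsilyl trifluoromethanesulfonate, CC(C)[Si](OS(=O)(=O)C(F)(F)F)(C(C)C)C(C)C
Why: Silyl triflate/amine silylation of both phenols together with soft enolisation of the methyl ketone should give the silyl enol ether in one operation, the bulky triisopropylsilyl group being chosen for this ring because it resists migration of silicon to a neighbouring enolate or ylide oxygen in later steps.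

Step 2
Reactants: 2 triisopropyl{1-[2,4-bis(TIPSO)phenyl]ethenyloxy}silane
Product: 3 2-bromo-1-[2,4-bis(TIPSO)phenyl]ethan-1-one
Conditions: N-bromosuccinimide, THF, −78 to 0 °C
Reagents that add atoms: N-bromosuccinimide, O=C1CCC(=O)N1Br
Why: Electrophilic α-bromination of a silyl enol ether is fast and regiospecific, and the enol ether is far more nucleophilic than the silylated arene.

Step 3
Reactants: 4 tert-butyl(4-iodophenoxy)dimethylsilane
Product: 5 3-[4-(TBSO)phenyl]propanal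
Conditions: Pd(OAc)2 (3 mol%), Bu4NCl, NaHCO3, DMF, 40 °C
Reagents that add atoms: prop-2-en-1-ol, C=CCO
Why: Heck arylation of allyl alcohol under phase-transfer conditions, in which β-hydride elimination toward the carbinol carbon and tautomerisation deliver the saturated 3-arylpropanal.

Step 4
Reactants: 5 3-[4-(TBSO)phenyl]propanal (2 equiv), 3 2-bromo-1-[2,4-bis(TIPSO)phenyl]ethan-1-one
Product: 6 (R)-2-[4-(TBSO)benzyl]-4-[2,4-bis(TIPSO)phenyl]-4-oxobutanal
Conditions: Ru(bpy)3Cl2 (0.5 mol%), (2R,5S)-2-tert-butyl-3,5-dimethylimidazolidin-4-one·CF3SO3H (20 mol%), 2,6-lutidine, DMF, visible light, rt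
Reagents that add atoms: none
Why: Photoredox organocatalytic α-alkylation of an aldehyde with a phenacyl bromide, in which the photoreduced ruthenium complex turns 3 into an electrophilic α-keto radical that adds to the Si face of the E-enamine of 5 (the Re face being shielded by the C5 methyl group of the catalyst), which should set the future tetrahydrofuran C3 as R.

Step 5
Reactants: 6 (R)-2-[4-(TBSO)benzyl]-4-[2,4-bis(TIPSO)phenyl]-4-oxobutanal
Product: 7 (R)-3-[4-(TBSO)benzyl]-1-[2,4-bis(TIPSO)phenyl]-4,4-dimethoxybutan-1-one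
Conditions: HC(OMe)3, MeOH, pyridinium p-toluenesulfonate (cat.), rt
Reagents that add atoms: trimethyl orthoformate, COC(OC)OC; methanol, CO
Why: Mild chemoselective acetalisation of the aldehyde in the presence of the hindered, electron-rich aryl ketone removes the acidic α-hydrogen and so secures the new stereocentre against racemisation.

Step 6
Reactants: 7 (R)-3-[4-(TBSO)benzyl]-1-[2,4-bis(TIPSO)phenyl]-4,4-dimethoxybutan-1-one, 8 4-(TBSO)benzaldehyde
Product: 10 (2S,3R)-3-[4-(TBSO)benzyl]-1-[2,4-bis(TIPSO)phenyl]-2-{(R)-hydroxy[4-(TBSO)phenyl]methyl}-4,4-dimethoxybutan-1-one, via E-enol borinate 9 (not isolated)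
Conditions: (c-C6H11)2BCl, Et3N, Et2O, 0 °C; then 8, −78 to −20 °C; MeOH, pH 7 buffer
Reagents that add atoms: none
Why: E-selective enolboration of an aryl alkyl ketone with a dialkylchloroborane followed by an anti-selective boron aldol through a Zimmerman–Traxler transition state, in which allylic 1,3-strain holds the C3–H in the enolate plane so that the aldehyde should approach anti to the branched dimethoxymethyl group, which together place the carbinol carbon (future C5, R) correctly relative to C3 while the ketone α-carbon is corrected in step 7.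

Step 7
Reactants: 10 (2S,3R)-3-[4-(TBSO)benzyl]-1-[2,4-bis(TIPSO)phenyl]-2-{(R)-hydroxy[4-(TBSO)phenyl]methyl}-4,4-dimethoxybutan-1-one
Product: 12 (3R,4R,5R)-3-[4-(TBSO)benzyl]-4-[2,4-bis(TIPSO)benzoyl]-2-methoxy-5-[4-(TBSO)phenyl]tetrahydrofuran (both C2 epimers), via all-cis acetal 11 (not isolated)
Conditions: camphorsulfonic acid (cat.), 4 Å molecular sieves, CH2Cl2, rt; then DBU (0.3 equiv), rt
Reagents that add atoms: none
Why: Acid-catalysed intramolecular transacetalisation (5-exo attack of the carbinol oxygen on the acyclic oxocarbenium ion) closes the ring as the all-cis acetal, and the amidine base then epimerises the ketone α-carbon C4 through its enol(ate) to the thermodynamically preferred all-trans array without touching C3 or C5.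

Step 8
Reactants: 3 2-bromo-1-[2,4-bis(TIPSO)phenyl]ethan-1-one
Product: 14 1-[2,4-bis(TIPSO)phenyl]-2-(triphenyl-λ5-phosphanylidene)ethan-1-one, via phosphonium bromide 13 (not isolated)
Conditions: PPh3, toluene, rt; then aq. Na2CO3, CH2Cl2
Reagents that add atoms: triphenylphosphine, c1ccc(cc1)P(c1ccccc1)c1ccccc1
Why: SN2 quaternisation of the phosphine by the α-bromo ketone and deprotonation of the acidic phosphonium salt by carbonate give the stabilised acyl ylide needed for the Wittig reaction.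

Step 9
Reactants: 15 7-hydroxy-2H-chromen-2-one
Product: 16 7-(MOMO)-2H-chromen-2-one
Conditions: MeOCH2Cl, i-Pr2NEt, CH2Cl2, 0 °C to rt
Reagents that add atoms: chloromethyl methyl ether, COCCl
Why: Standard O-alkylation of a phenol to its methoxymethyl ether, which will be shed in the acid step that closes the dihydrobenzofuran.

Step 10
Reactants: 17 4-bromobenzene-1,3-diol
Product: 18 1-bromo-2,4-bis(TBSO)benzene
Conditions: t-BuMe2SiCl, imidazole, DMF, rt
Reagents that add atoms: tert-butyldimethylsilyl chloride, CC(C)(C)[Si](C)(C)Cl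
Why: Imidazole-promoted silylation of both phenols installs the protecting groups that persist to the last step.

Step 11
Reactants: 18 1-bromo-2,4-bis(TBSO)benzene
Product: 20 [2,4-bis(TBSO)phenyl]boronic acid, via Grignard reagent 19 (not isolated)
Conditions: Mg, THF, 40 °C; B(OMe)3, −78 °C to rt; 1 M HCl, 0 °C (brief)
Reagents that add atoms: trimethyl borate, COB(OC)OC; water, O
Why: Borylation of an aryl Grignard reagent with a trialkyl borate, magnesium being used in place of lithium because an ortho-silyloxy aryllithium would suffer oxygen-to-carbon silyl migration.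

Step 12
Reactants: 16 7-(MOMO)-2H-chromen-2-one, 20 [2,4-bis(TBSO)phenyl]boronic acid (excess)
Product: 21 (S)-4-[2,4-bis(TBSO)phenyl]-7-(MOMO)chroman-2-one
Conditions: Rh(acac)(C2H4)2 (3 mol%), (R)-SEGPHOS (3.3 mol%), 1,4-dioxane/H2O (10:1), 60 °C
Reagents that add atoms: none
Why: Hayashi–Miyaura rhodium-catalysed asymmetric 1,4-addition of an arylboronic acid to a coumarin, in which the (R)-SEGPHOS aryl-rhodium species should add to the lactone alkene with the facial sense established for 4-arylchroman-2-ones, which corresponds here to the (4S) centre that later becomes the diarylmethine carbon.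

Step 13
Reactants: 22 3-bromo-4-hydroxybenzaldehyde
Product: 23 3-bromo-4-(MOMO)benzaldehyde
Conditions: MeOCH2Cl, i-Pr2NEt, CH2Cl2, 0 °C to rt
Reagents that add atoms: chloromethyl methyl ether, COCCl
Why: Standard methoxymethyl protection of the phenol that will later become the dihydrobenzofuran oxygen.

Step 14
Reactants: 23 3-bromo-4-(MOMO)benzaldehyde
Product: 24 2-[3-bromo-4-(MOMO)phenyl]-1,3-dioxolane
Conditions: HOCH2CH2OH, pyridinium p-toluenesulfonate (cat.), benzene, reflux with removal of water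
Reagents that add atoms: ethane-1,2-diol, OCCO
Why: Mildly acid-catalysed acetalisation masks the aldehyde against the enolate, hydride and Grignard reagents of steps 15 to 17 while leaving the aryl methoxymethyl ether intact.

Step 15
Reactants: 21 (S)-4-[2,4-bis(TBSO)phenyl]-7-(MOMO)chroman-2-one, 24 2-[3-bromo-4-(MOMO)phenyl]-1,3-dioxolane
Product: 26 (3R,4S)-4-[2,4-bis(TBSO)phenyl]-3-[5-(1,3-dioxolan-2-yl)-2-(MOMO)phenyl]-7-(MOMO)chroman-2-one, via chlorozinc enolate 25 (not isolated)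
Conditions: LiN(SiMe3)2, THF, −78 °C; ZnCl2, −78 to 0 °C; then 24, Pd(dba)2 (5 mol%), P(t-Bu)3 (5 mol%), rt to 50 °C
Reagents that add atoms: none
Why: Palladium-catalysed α-arylation of a lactone through its zinc enolate (Negishi-type coupling), the zinc enolate being used to suppress ketene formation from the aryl ester, and the new C3 stereocentre should settle trans to the C4 aryl group because the α-aryl lactone proton is acidic and the product equilibrates to the more stable trans-3,4-diaryl lactone.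

Step 16
Reactants: 26 (3R,4S)-4-[2,4-bis(TBSO)phenyl]-3-[5-(1,3-dioxolan-2-yl)-2-(MOMO)phenyl]-7-(MOMO)chroman-2-one
Product: 27 (3R,4S)-4-[2,4-bis(TBSO)phenyl]-3-[5-(1,3-dioxolan-2-yl)-2-(MOMO)phenyl]-7-(MOMO)chroman-2-ol (both C2 epimers)
Conditions: i-Bu2AlH, CH2Cl2, −78 °C; aq. KNaC4H4O6 (tartrate) work-up
Reagents that add atoms: none
Why: Low-temperature partial reduction of a lactone to its lactol by a dialkylaluminium hydride, the tetrahedral aluminium alkoxide surviving until work-up, with the lactol centre formed as a mixture that is erased in step 17.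

Step 17
Reactants: 27 (3R,4S)-4-[2,4-bis(TBSO)phenyl]-3-[5-(1,3-dioxolan-2-yl)-2-(MOMO)phenyl]-7-(MOMO)chroman-2-ol, 28 (4-bromophenoxy)(tert-butyl)dimethylsilane
Product: 30 (2R,3S)-3-[2,4-bis(TBSO)phenyl]-2-[5-(1,3-dioxolan-2-yl)-2-(MOMO)phenyl]-3-[2-hydroxy-4-(MOMO)phenyl]-1-[4-(TBSO)phenyl]propan-1-ol (both C1 epimers), via Grignard reagent 29 (not isolated)
Conditions: Mg, THF, 40 °C (28, 3 equiv); then 27, 0 °C to rt; aq. NH4Cl
Reagents that add atoms: none
Why: Grignard addition to the open hydroxy-aldehyde form of a lactol (the first equivalent deprotonates it), giving a carbinol whose configuration is irrelevant because this carbon is ionised in step 19.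

Step 18
Reactants: 30 (2R,3S)-3-[2,4-bis(TBSO)phenyl]-2-[5-(1,3-dioxolan-2-yl)-2-(MOMO)phenyl]-3-[2-hydroxy-4-(MOMO)phenyl]-1-[4-(TBSO)phenyl]propan-1-ol
Product: 31 (2R,3S)-3-[2,4-bis(TBSO)phenyl]-2-[5-(1,3-dioxolan-2-yl)-2-(MOMO)phenyl]-3-[4-(MOMO)-2-(TBSO)phenyl]-1-[4-(TBSO)phenyl]propan-1-ol
Conditions: t-BuMe2SiCl (1.1 equiv), imidazole, DMF, 0 °C
Reagents that add atoms: tert-butyldimethylsilyl chloride, CC(C)(C)[Si](C)(C)Cl
Why: Chemoselective silylation of the phenol over the hindered secondary benzylic alcohol caps the one oxygen that could otherwise close a six-membered flavan ring in step 19.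

Step 19
Reactants: 31 (2R,3S)-3-[2,4-bis(TBSO)phenyl]-2-[5-(1,3-dioxolan-2-yl)-2-(MOMO)phenyl]-3-[4-(MOMO)-2-(TBSO)phenyl]-1-[4-(TBSO)phenyl]propan-1-ol
Product: 32 (2R,3R)-3-{(S)-[2,4-bis(TBSO)phenyl][4-hydroxy-2-(TBSO)phenyl]methyl}-2-[4-(TBSO)phenyl]-2,3-dihydro-1-benzofuran-5-carbaldehyde
Conditions: CF3CO2H, CH2Cl2, H2O (2 vol%), 0 °C to rt
Reagents that add atoms: water, O
Why: SN1-type dihydrobenzofuran closure known from oligostilbene chemistry, in which acid ionises the 4-silyloxybenzylic alcohol and the cation is captured in a 5-exo fashion by the ortho oxygen of the acetal-bearing ring (its methoxymethyl group being lost from the oxonium ion or hydrolysed), the aryl group at the new C2 stereocentre settling trans to the C3 substituent under steric and thermodynamic control, while the second methoxymethyl ether and the dioxolane are hydrolysed in the same pot and the aryl silyl ethers survive.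

Step 20
Reactants: 32 (2R,3R)-3-{(S)-[2,4-bis(TBSO)phenyl][4-hydroxy-2-(TBSO)phenyl]methyl}-2-[4-(TBSO)phenyl]-2,3-dihydro-1-benzofuran-5-carbaldehyde, 12 (3R,4R,5R)-3-[4-(TBSO)benzyl]-4-[2,4-bis(TIPSO)benzoyl]-2-methoxy-5-[4-(TBSO)phenyl]tetrahydrofuran
Product: 35 (2R,3R)-3-{(R)-[2,4-bis(TBSO)phenyl][5-{(2R,3R,4R,5R)-3-[4-(TBSO)benzyl]-4-[2,4-bis(TIPSO)benzoyl]-5-[4-(TBSO)phenyl]oxolan-2-yl}-4-hydroxy-2-(TBSO)phenyl]methyl}-2-[4-(TBSO)phenyl]-2,3-dihydro-1-benzofuran-5-carbaldehyde, via oxocarbenium triflate 33 (not isolated), via O-aryl acetal 34 (not isolated)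
Conditions: Me3SiOTf (0.3 equiv), 4 Å molecular sieves, CH2Cl2, −78 to 0 °C
Reagents that add atoms: none
Why: Me3SiOTf ionises either anomer of 12 to the same five-membered oxocarbenium ion 33, which is first captured by the only free phenolic oxygen of 32 (the C4 hydroxyl of the central resorcinol ring) to give O-aryl acetal 34 and then, on warming, re-ionises within the ion pair and attacks C5 of that ring (ortho to the phenol oxygen, para to the silyloxy group at C2) in a Fries-type oxygen-to-carbon shift. The closest known reaction type is the Friedel–Crafts C-arylation of furanosyl and 2-alkoxytetrahydrofuran acetals with phenols by O- to C-glycoside rearrangement. No ring is closed in the forward sense, but the tetrahydrofuran of the product can open at the C2–O1 bond to an ortho-quinone methide and re-close by 5-exo-trig addition of the C5-bound oxygen to the exocyclic methide carbon, which makes C2 configurationally mobile under the reaction conditions. The single new stereocentre C2 should end R, with the aryl group trans to the benzyl group at C3, because the arene adds to the envelope oxocarbenium ion anti to the adjacent C3 substituent and because the all-trans 2,3,4,5-tetrasubstituted ring is the thermodynamic sink of the reversible opening, so both anomers of 12 and any C2 epimer converge on one configuration. The step needs regioselectivity for C5 over C3 of the central ring and chemoselectivity over the pendant resorcinol ring, the 4-silyloxyphenyl rings and the aldehyde, and these are secured because the free hydroxyl steers the electrophile to its own ring through 34, C3 is flanked by the bulky silyl ether, the pendant ring carries two silyl ethers and no free hydroxyl, and the aryl aldehyde is far less electrophilic than 33 at low temperature.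

Step 21
Reactants: 35 the coupled aldehyde of step 20, 14 1-[2,4-bis(TIPSO)phenyl]-2-(triphenyl-λ5-phosphanylidene)ethan-1-one
Product: 36 deca-O-silyl isolophirachalcone (six TBS and four TIPS ethers; the central C4 hydroxyl free)
Conditions: toluene, 90 °C
Reagents that add atoms: none
Why: Wittig olefination with a stabilised acyl ylide is neutral, selective for the aldehyde over the hindered aryl ketone and E-selective, so it should install the chalcone enone without disturbing the β-alkoxy ketone of the tetrahydrofuran.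

Step 22
Reactants: 36 deca-O-silyl isolophirachalcone
Product: 37 isolophirachalcone
Conditions: Bu4NF/AcOH (1:1, 12 equiv), THF, 0 °C to rt
Reagents that add atoms: none
Why: Fluoride-mediated cleavage of aryl silyl ethers buffered with acetic acid should free all ten phenols under near-neutral conditions that spare the enone, the two benzylic cyclic ethers and the epimerisable ketone α-carbon.

**Compound list**

1 | 1-(2,4-dihydroxyphenyl)ethan-1-one | CC(=O)c1ccc(O)cc1O | starting material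
2 | triisopropyl{1-[2,4-bis(TIPSO)phenyl]ethenyloxy}silane | C=C(O[Si](C(C)C)(C(C)C)C(C)C)c1ccc(O[Si](C(C)C)(C(C)C)C(C)C)cc1O[Si](C(C)C)(C(C)C)C(C)C | intermediate
3 | 2-bromo-1-[2,4-bis(TIPSO)phenyl]ethan-1-one | O=C(CBr)c1ccc(O[Si](C(C)C)(C(C)C)C(C)C)cc1O[Si](C(C)C)(C(C)C)C(C)C | intermediate
4 | tert-butyl(4-iodophenoxy)dimethylsilane | CC(C)(C)[Si](C)(C)Oc1ccc(I)cc1 | starting material
5 | 3-[4-(TBSO)phenyl]propanal | O=CCCc1ccc(O[Si](C)(C)C(C)(C)C)cc1 | intermediate
6 | (R)-2-[4-(TBSO)benzyl]-4-[2,4-bis(TIPSO)phenyl]-4-oxobutanal | O=C[C@H](Cc1ccc(O[Si](C)(C)C(C)(C)C)cc1)CC(=O)c1ccc(O[Si](C(C)C)(C(C)C)C(C)C)cc1O[Si](C(C)C)(C(C)C)C(C)C | intermediate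
7 | (R)-3-[4-(TBSO)benzyl]-1-[2,4-bis(TIPSO)phenyl]-4,4-dimethoxybutan-1-one | COC(OC)[C@H](Cc1ccc(O[Si](C)(C)C(C)(C)C)cc1)CC(=O)c1ccc(O[Si](C(C)C)(C(C)C)C(C)C)cc1O[Si](C(C)C)(C(C)C)C(C)C | intermediate
8 | 4-(TBSO)benzaldehyde | O=Cc1ccc(O[Si](C)(C)C(C)(C)C)cc1 | starting material
9 | E-enol dicyclohexylborinate of 7 (not isolated) | COC(OC)[C@H](Cc1ccc(O[Si](C)(C)C(C)(C)C)cc1)/C=C(/OB(C1CCCCC1)C1CCCCC1)c1ccc(O[Si](C(C)C)(C(C)C)C(C)C)cc1O[Si](C(C)C)(C(C)C)C(C)C | intermediate
10 | (2S,3R)-3-[4-(TBSO)benzyl]-1-[2,4-bis(TIPSO)phenyl]-2-{(R)-hydroxy[4-(TBSO)phenyl]methyl}-4,4-dimethoxybutan-1-one (anti aldol) | COC(OC)[C@H](Cc1ccc(O[Si](C)(C)C(C)(C)C)cc1)[C@H](C(=O)c1ccc(O[Si](C(C)C)(C(C)C)C(C)C)cc1O[Si](C(C)C)(C(C)C)C(C)C)[C@@H](O)c1ccc(O[Si](C)(C)C(C)(C)C)cc1 | intermediate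
11 | (3R,4S,5R)-3-[4-(TBSO)benzyl]-4-[2,4-bis(TIPSO)benzoyl]-2-methoxy-5-[4-(TBSO)phenyl]tetrahydrofuran, all-cis at C3 to C5, both C2 epimers (not isolated) | COC1O[C@@H](c2ccc(O[Si](C)(C)C(C)(C)C)cc2)[C@@H](C(=O)c2ccc(O[Si](C(C)C)(C(C)C)C(C)C)cc2O[Si](C(C)C)(C(C)C)C(C)C)[C@H]1Cc1ccc(O[Si](C)(C)C(C)(C)C)cc1 | intermediate
12 | (3R,4R,5R)-3-[4-(TBSO)benzyl]-4-[2,4-bis(TIPSO)benzoyl]-2-methoxy-5-[4-(TBSO)phenyl]tetrahydrofuran, all-trans at C3 to C5, both C2 epimers | COC1O[C@@H](c2ccc(O[Si](C)(C)C(C)(C)C)cc2)[C@H](C(=O)c2ccc(O[Si](C(C)C)(C(C)C)C(C)C)cc2O[Si](C(C)C)(C(C)C)C(C)C)[C@H]1Cc1ccc(O[Si](C)(C)C(C)(C)C)cc1 | intermediate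
13 | {2-[2,4-bis(TIPSO)phenyl]-2-oxoethyl}triphenylphosphonium bromide (not isolated) | [Br-].O=C(C[P+](c1ccccc1)(c1ccccc1)c1ccccc1)c1ccc(O[Si](C(C)C)(C(C)C)C(C)C)cc1O[Si](C(C)C)(C(C)C)C(C)C | intermediate
14 | 1-[2,4-bis(TIPSO)phenyl]-2-(triphenyl-λ5-phosphanylidene)ethan-1-one | O=C(C=P(c1ccccc1)(c1ccccc1)c1ccccc1)c1ccc(O[Si](C(C)C)(C(C)C)C(C)C)cc1O[Si](C(C)C)(C(C)C)C(C)C | intermediate
15 | 7-hydroxy-2H-chromen-2-one (umbelliferone) | O=c1ccc2ccc(O)cc2o1 | starting material
16 | 7-(MOMO)-2H-chromen-2-one | COCOc1ccc2ccc(=O)oc2c1 | intermediate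
17 | 4-bromobenzene-1,3-diol | Oc1ccc(Br)c(O)c1 | starting material
18 | 1-bromo-2,4-bis(TBSO)benzene | Brc1ccc(O[Si](C)(C)C(C)(C)C)cc1O[Si](C)(C)C(C)(C)C | intermediate
19 | [2,4-bis(TBSO)phenyl]magnesium bromide (not isolated) | Br[Mg]c1ccc(O[Si](C)(C)C(C)(C)C)cc1O[Si](C)(C)C(C)(C)C | intermediate
20 | [2,4-bis(TBSO)phenyl]boronic acid | OB(O)c1ccc(O[Si](C)(C)C(C)(C)C)cc1O[Si](C)(C)C(C)(C)C | intermediate
21 | (S)-4-[2,4-bis(TBSO)phenyl]-7-(MOMO)chroman-2-one | O=C1C[C@H](c2ccc(O[Si](C)(C)C(C)(C)C)cc2O[Si](C)(C)C(C)(C)C)c2ccc(OCOC)cc2O1 | intermediate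
22 | 3-bromo-4-hydroxybenzaldehyde | O=Cc1ccc(O)c(Br)c1 | starting material
23 | 3-bromo-4-(MOMO)benzaldehyde | COCOc1ccc(C=O)cc1Br | intermediate
24 | 2-[3-bromo-4-(MOMO)phenyl]-1,3-dioxolane | COCOc1ccc(C2OCCO2)cc1Br | intermediate
25 | chlorozinc enolate of 21 (not isolated) | Cl[Zn]OC1=C[C@H](c2ccc(O[Si](C)(C)C(C)(C)C)cc2O[Si](C)(C)C(C)(C)C)c2ccc(OCOC)cc2O1 | intermediate
26 | (3R,4S)-4-[2,4-bis(TBSO)phenyl]-3-[5-(1,3-dioxolan-2-yl)-2-(MOMO)phenyl]-7-(MOMO)chroman-2-one (3,4-trans) | O=C1[C@@H](c2cc(C3OCCO3)ccc2OCOC)[C@H](c2ccc(O[Si](C)(C)C(C)(C)C)cc2O[Si](C)(C)C(C)(C)C)c2ccc(OCOC)cc2O1 | intermediate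
27 | (3R,4S)-4-[2,4-bis(TBSO)phenyl]-3-[5-(1,3-dioxolan-2-yl)-2-(MOMO)phenyl]-7-(MOMO)chroman-2-ol, both C2 epimers | OC1[C@@H](c2cc(C3OCCO3)ccc2OCOC)[C@H](c2ccc(O[Si](C)(C)C(C)(C)C)cc2O[Si](C)(C)C(C)(C)C)c2ccc(OCOC)cc2O1 | intermediate
28 | (4-bromophenoxy)(tert-butyl)dimethylsilane | Brc1ccc(O[Si](C)(C)C(C)(C)C)cc1 | starting material
29 | [4-(TBSO)phenyl]magnesium bromide (not isolated) | Br[Mg]c1ccc(O[Si](C)(C)C(C)(C)C)cc1 | intermediate
30 | (2R,3S)-3-[2,4-bis(TBSO)phenyl]-2-[5-(1,3-dioxolan-2-yl)-2-(MOMO)phenyl]-3-[2-hydroxy-4-(MOMO)phenyl]-1-[4-(TBSO)phenyl]propan-1-ol, both C1 epimers | OC(c1ccc(O[Si](C)(C)C(C)(C)C)cc1)[C@@H](c1cc(C2OCCO2)ccc1OCOC)[C@H](c1ccc(O[Si](C)(C)C(C)(C)C)cc1O[Si](C)(C)C(C)(C)C)c1ccc(OCOC)cc1O | intermediate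
31 | (2R,3S)-3-[2,4-bis(TBSO)phenyl]-2-[5-(1,3-dioxolan-2-yl)-2-(MOMO)phenyl]-3-[4-(MOMO)-2-(TBSO)phenyl]-1-[4-(TBSO)phenyl]propan-1-ol, both C1 epimers | OC(c1ccc(O[Si](C)(C)C(C)(C)C)cc1)[C@@H](c1cc(C2OCCO2)ccc1OCOC)[C@H](c1ccc(O[Si](C)(C)C(C)(C)C)cc1O[Si](C)(C)C(C)(C)C)c1ccc(OCOC)cc1O[Si](C)(C)C(C)(C)C | intermediate
32 | (2R,3R)-3-{(S)-[2,4-bis(TBSO)phenyl][4-hydroxy-2-(TBSO)phenyl]methyl}-2-[4-(TBSO)phenyl]-2,3-dihydro-1-benzofuran-5-carbaldehyde | O=Cc1ccc2c(c1)[C@@H]([C@H](c1ccc(O[Si](C)(C)C(C)(C)C)cc1O[Si](C)(C)C(C)(C)C)c1ccc(O)cc1O[Si](C)(C)C(C)(C)C)[C@H](c1ccc(O[Si](C)(C)C(C)(C)C)cc1)O2 | intermediate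
33 | (3R,4R,5R)-3-[4-(TBSO)benzyl]-4-[2,4-bis(TIPSO)benzoyl]-5-[4-(TBSO)phenyl]-4,5-dihydro-3H-furan-1-ium triflate, the oxocarbenium ion of 12 (not isolated) | [O-]S(=O)(=O)C(F)(F)F.C1=[O+][C@@H](c2ccc(O[Si](C)(C)C(C)(C)C)cc2)[C@H](C(=O)c2ccc(O[Si](C(C)C)(C(C)C)C(C)C)cc2O[Si](C(C)C)(C(C)C)C(C)C)[C@H]1Cc1ccc(O[Si](C)(C)C(C)(C)C)cc1 | intermediate
34 | O-aryl acetal: 32 bonded through its phenolic oxygen to C2 of the tetrahydrofuran of 12, both C2 epimers (not isolated) | O=Cc1ccc2c(c1)[C@@H]([C@H](c1ccc(O[Si](C)(C)C(C)(C)C)cc1O[Si](C)(C)C(C)(C)C)c1ccc(OC3O[C@@H](c4ccc(O[Si](C)(C)C(C)(C)C)cc4)[C@H](C(=O)c4ccc(O[Si](C(C)C)(C(C)C)C(C)C)cc4O[Si](C(C)C)(C(C)C)C(C)C)[C@H]3Cc3ccc(O[Si](C)(C)C(C)(C)C)cc3)cc1O[Si](C)(C)C(C)(C)C)[C@H](c1ccc(O[Si](C)(C)C(C)(C)C)cc1)O2 | intermediate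
35 | (2R,3R)-3-{(R)-[2,4-bis(TBSO)phenyl][5-{(2R,3R,4R,5R)-3-[4-(TBSO)benzyl]-4-[2,4-bis(TIPSO)benzoyl]-5-[4-(TBSO)phenyl]oxolan-2-yl}-4-hydroxy-2-(TBSO)phenyl]methyl}-2-[4-(TBSO)phenyl]-2,3-dihydro-1-benzofuran-5-carbaldehyde | O=Cc1ccc2c(c1)[C@@H]([C@H](c1ccc(O[Si](C)(C)C(C)(C)C)cc1O[Si](C)(C)C(C)(C)C)c1cc([C@@H]3O[C@@H](c4ccc(O[Si](C)(C)C(C)(C)C)cc4)[C@H](C(=O)c4ccc(O[Si](C(C)C)(C(C)C)C(C)C)cc4O[Si](C(C)C)(C(C)C)C(C)C)[C@H]3Cc3ccc(O[Si](C)(C)C(C)(C)C)cc3)c(O)cc1O[Si](C)(C)C(C)(C)C)[C@H](c1ccc(O[Si](C)(C)C(C)(C)C)cc1)O2 | intermediate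
36 | deca-O-silyl isolophirachalcone: 35 with the aldehyde replaced by the (E)-3-[2,4-bis(TIPSO)phenyl]-3-oxoprop-1-enyl group | O=C(/C=C/c1ccc2c(c1)[C@@H]([C@H](c1ccc(O[Si](C)(C)C(C)(C)C)cc1O[Si](C)(C)C(C)(C)C)c1cc([C@@H]3O[C@@H](c4ccc(O[Si](C)(C)C(C)(C)C)cc4)[C@H](C(=O)c4ccc(O[Si](C(C)C)(C(C)C)C(C)C)cc4O[Si](C(C)C)(C(C)C)C(C)C)[C@H]3Cc3ccc(O[Si](C)(C)C(C)(C)C)cc3)c(O)cc1O[Si](C)(C)C(C)(C)C)[C@H](c1ccc(O[Si](C)(C)C(C)(C)C)cc1)O2)c1ccc(O[Si](C(C)C)(C(C)C)C(C)C)cc1O[Si](C(C)C)(C(C)C)C(C)C | intermediate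
37 | isolophirachalcone | O=C(/C=C/c1ccc2c(c1)[C@@H]([C@H](c1ccc(O)cc1O)c1cc([C@@H]3O[C@@H](c4ccc(O)cc4)[C@H](C(=O)c4ccc(O)cc4O)[C@H]3Cc3ccc(O)cc3)c(O)cc1O)[C@H](c1ccc(O)cc1)O2)c1ccc(O)cc1O | target

**Step count and risks**

Total step count: 22. Longest linear sequence: 11 steps (steps 10, 11, 12, 15, 16, 17, 18, 19, 20, 21, 22).

Steps most likely to fail:

Step 20 (key coupling). The union may stop at the O-aryl acetal, alkylate the silylated pendant ring instead of the central ring, or lose silyl groups to the acid before the carbon–carbon bond forms. Fallback: the same bond would be made by a nickel-catalysed reductive cross-coupling through a C2 radical. It sets out from 32 and 12. Iodination of 32 ortho to the free hydroxyl (N-iodosuccinimide, CH2Cl2, 0 °C) should give the C5-iodinated phenol F1, and 12 would be converted with Me3SiBr in CH2Cl2 into the anomeric bromide F2. NiBr2(diglyme), 4,4′-di-tert-butyl-2,2′-bipyridine and zinc powder in N,N-dimethylacetamide would then join F1 and F2, the nickel-bound aryl group being delivered to the anomeric radical trans to the C3 benzyl group from either anomer. The sequence comes back to the route at 35.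

Step 6 (anti aldol). Enolate geometry may erode, or the aldehyde may fail to discriminate between the benzyl and dimethoxymethyl groups at C3, giving the wrong relative configuration at the carbinol carbon; retro-aldol on work-up is a further hazard. Fallback: the carbinol centre would be set by catalyst control instead of substrate control. It sets out from 7. Soft-enolisation C-acylation (MgBr2·OEt2, i-Pr2NEt, 4-(tert-butyldimethylsilyloxy)benzoyl chloride, CH2Cl2) should give the 1,3-diketone F3. Asymmetric transfer hydrogenation with RuCl(p-cymene)[(R,R)-TsDPEN] in HCO2H/Et3N should then reduce the less hindered 4-silyloxybenzoyl ketone with dynamic kinetic resolution at the acidic carbon between the carbonyl groups, giving 10 and/or its epimer at that carbon, the syn hydroxy ketone F4. Step 7 converts both into the same acetal, so the fallback comes back to the route at 12.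

Step 15 (lactone α-arylation). The aryl ester enolate may fragment to a ketene, transmetalation to the hindered ortho-substituted arylpalladium species may be slow, or a second arylation may occur. Fallback: the polarity would be inverted, with an electrophilic α-carbon and a nucleophilic arene. It sets out from 21 and 24. The lactone would be brominated at C3 (LiN(SiMe3)2, then N-bromosuccinimide, THF, −78 °C) to the 3-bromo lactone F5. Bromide 24 would be converted by Miyaura borylation (bis(pinacolato)diboron, PdCl2(dppf), KOAc, 1,4-dioxane, 80 °C) into the aryl pinacol boronate F6. Suzuki–Miyaura coupling of the α-bromo lactone with the boronate (Pd(OAc)2, P(o-tol)3, K3PO4, THF/H2O), followed by brief equilibration with DBU, should give the trans lactone and comes back to the route at 26.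

Further compounds
F1 | step 20 | (2R,3R)-3-{(R)-[2,4-bis(TBSO)phenyl][4-hydroxy-5-iodo-2-(TBSO)phenyl]methyl}-2-[4-(TBSO)phenyl]-2,3-dihydro-1-benzofuran-5-carbaldehyde | O=Cc1ccc2c(c1)[C@@H]([C@H](c1ccc(O[Si](C)(C)C(C)(C)C)cc1O[Si](C)(C)C(C)(C)C)c1cc(I)c(O)cc1O[Si](C)(C)C(C)(C)C)[C@H](c1ccc(O[Si](C)(C)C(C)(C)C)cc1)O2
F2 | step 20 | (3R,4R,5R)-2-bromo-3-[4-(TBSO)benzyl]-4-[2,4-bis(TIPSO)benzoyl]-5-[4-(TBSO)phenyl]tetrahydrofuran, both C2 epimers | BrC1O[C@@H](c2ccc(O[Si](C)(C)C(C)(C)C)cc2)[C@H](C(=O)c2ccc(O[Si](C(C)C)(C(C)C)C(C)C)cc2O[Si](C(C)C)(C(C)C)C(C)C)[C@H]1Cc1ccc(O[Si](C)(C)C(C)(C)C)cc1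
F3 | step 6 | 2-[(R)-1-[4-(TBSO)phenyl]-3,3-dimethoxypropan-2-yl]-1-[2,4-bis(TIPSO)phenyl]-3-[4-(TBSO)phenyl]propane-1,3-dione, both C2 epimers | COC(OC)[C@H](Cc1ccc(O[Si](C)(C)C(C)(C)C)cc1)C(C(=O)c1ccc(O[Si](C)(C)C(C)(C)C)cc1)C(=O)c1ccc(O[Si](C(C)C)(C(C)C)C(C)C)cc1O[Si](C(C)C)(C(C)C)C(C)C
F4 | step 6 | (2R,3R)-3-[4-(TBSO)benzyl]-1-[2,4-bis(TIPSO)phenyl]-2-{(R)-hydroxy[4-(TBSO)phenyl]methyl}-4,4-dimethoxybutan-1-one (syn aldol, C2 epimer of 10) | COC(OC)[C@H](Cc1ccc(O[Si](C)(C)C(C)(C)C)cc1)[C@@H](C(=O)c1ccc(O[Si](C(C)C)(C(C)C)C(C)C)cc1O[Si](C(C)C)(C(C)C)C(C)C)[C@@H](O)c1ccc(O[Si](C)(C)C(C)(C)C)cc1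
F5 | step 15 | (4S)-3-bromo-4-[2,4-bis(TBSO)phenyl]-7-(MOMO)chroman-2-one, both C3 epimers | O=C1C(Br)[C@H](c2ccc(O[Si](C)(C)C(C)(C)C)cc2O[Si](C)(C)C(C)(C)C)c2ccc(OCOC)cc2O1
F6 | step 15 | 2-[5-(1,3-dioxolan-2-yl)-2-(MOMO)phenyl]-4,4,5,5-tetramethyl-1,3,2-dioxaborolane | COCOc1ccc(C2OCCO2)cc1B1OC(C)(C)C(C)(C)O1
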